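The furan, the only ring, hangs by its C3 on the propyl tether from chain C6 and is otherwise unsubstituted. That lets its C3=C4 bond be the disconnection: ring atoms O1, C2 and C5 are carried open-chain as a mixed acrolein acetal of a 2-alkylallyl alcohol. In one operation, ring-closing metathesis joins the 1,1-disubstituted alkene to the acetal vinyl group and acid then expels methanol, giving the aromatic ring. The precursor 28 is the complete diester skeleton: chain C2 and C6 come from two oxazolidinone allylations, the acids are already differentiated (methyl and 2-(trimethylsilyl)ethyl esters), and the acetal arm is attached by a B-alkyl Suzuki coupling, so the furan appears only at the end.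

Key step: step 13

Remark: chain locants are those of the heptanedioate (C1 methyl ester carbon, C7 free-acid carbon); the acetal carbon in 26, 28 and 29 is left unresolved because it ends as furan C5.

Step 1
Reactants: 1 (4-carboxybutyl)triphenylphosphonium bromide; 2 acetone
Product: 4 6-methylhept-5-enoic acid, via phosphonium ylide 3 (not isolated)
Conditions: NaN(SiMe3)2 (2.2 equiv), THF, 0 °C to rt; acetone, 0 °C to rt; then 1 M HCl
Reagents that add atoms: none
Why: Wittig olefination: the non-stabilised ylide (two equivalents of base because of the free acid) should add to acetone and collapse to the trisubstituted alkene, and base extraction frees the acid from triphenylphosphine oxide.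

Step 2
Reactants: 4 6-methylhept-5-enoic acid; 5 (R)-4-benzyloxazolidin-2-one
Product: 7 (R)-4-benzyl-3-(6-methylhept-5-enoyl)oxazolidin-2-one, via mixed pivalic anhydride 6 (not isolated)
Conditions: t-BuCOCl, Et3N, THF, −20 °C; then LiCl, 5, −20 °C to rt
Reagents that add atoms: none
Why: N-acylation of the oxazolidinone by a mixed pivalic anhydride under LiCl/Et3N is the standard mild entry to Evans imides and avoids an acid chloride next to the acid-sensitive trisubstituted alkene.

Step 3
Reactants: 7 (R)-4-benzyl-3-(6-methylhept-5-enoyl)oxazolidin-2-one; 8 allyl iodide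
Product: 10 (R)-4-benzyl-3-[(S)-2-allyl-6-methylhept-5-enoyl]oxazolidin-2-one, via sodium Z-enolate 9 (not isolated)
Conditions: NaN(SiMe3)2 (1.1 equiv), THF, −78 °C; allyl iodide (3 equiv), −78 to −45 °C
Reagents that add atoms: none
Why: Evans asymmetric alkylation: the chelated sodium Z-enolate should be attacked by the activated allylic iodide on the face away from the benzyl group of the (R)-auxiliary, which fixes C2 (S here only because allyl outranks the methylpentenyl chain; the same centre is 2R in the target).

Step 4
Reactants: 10 (R)-4-benzyl-3-[(S)-2-allyl-6-methylhept-5-enoyl]oxazolidin-2-one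
Product: 11 methyl (S)-2-allyl-6-methylhept-5-enoate
Conditions: MeMgBr, MeOH, CH2Cl2, 0 °C; then 1 M HCl
Reagents that add atoms: methoxymagnesium bromide, CO[Mg]Br
Why: Transesterification of the imide: magnesium-bound methoxide should attack the chelated exocyclic carbonyl, giving the methyl ester without touching C2 and releasing auxiliary 5 for reuse.

Step 5
Reactants: 11 methyl (S)-2-allyl-6-methylhept-5-enoate; 12 allyl bromoacetate
Product: 14 7-allyl 1-methyl (R)-2-(4-methylpent-3-en-1-yl)heptanedioate, via B-alkyl-9-BBN adduct 13 (not isolated)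
Conditions: 9-BBN (1.05 equiv), THF, 0 °C to rt; then 12, 2,6-di-tert-butylphenol, KOtBu, THF, 0 °C
Reagents that add atoms: none
Why: Hydroboration followed by organoborane alkylation of an α-bromo ester (Brown alkylation): 9-BBN should add only to the terminal alkene in the anti-Markovnikov sense, and the bromoacetate enolate made by the hindered phenoxide should form a borate from which the primary alkyl group migrates to carbon with loss of bromide, so that protonolysis leaves the chain two carbons longer (C6 and C7) with the methyl ester and C2 untouched.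

Step 6
Reactants: 14 7-allyl 1-methyl (R)-2-(4-methylpent-3-en-1-yl)heptanedioate
Product: 15 (R)-2-(4-methylpent-3-en-1-yl)heptanedioic acid 1-methyl ester
Conditions: Pd(PPh3)4 (3 mol%), morpholine, THF, rt; then dilute acid wash
Reagents that add atoms: none
Why: Palladium-catalysed deallylation (Tsuji–Trost type): zerovalent palladium should ionise only the allyl ester to a π-allyl complex that morpholine captures, leaving the methyl ester and the trisubstituted alkene alone.

Step 7
Reactants: 15 (R)-2-(4-methylpent-3-en-1-yl)heptanedioic acid 1-methyl ester; 5 (R)-4-benzyloxazolidin-2-one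
Product: 17 methyl (R)-7-[(R)-4-benzyl-2-oxooxazolidin-3-yl]-2-(4-methylpent-3-en-1-yl)-7-oxoheptanoate, via mixed pivalic anhydride 16 (not isolated)
Conditions: t-BuCOCl, Et3N, THF, −20 °C; then LiCl, 5, −20 °C to rt
Reagents that add atoms: none
Why: The same mixed-anhydride N-acylation as in step 2 should work unchanged, since the distal methyl ester is inert to these conditions.

Step 8
Reactants: 17 methyl (R)-7-[(R)-4-benzyl-2-oxooxazolidin-3-yl]-2-(4-methylpent-3-en-1-yl)-7-oxoheptanoate; 8 allyl iodide
Product: 19 methyl (2R,6S)-6-allyl-7-[(R)-4-benzyl-2-oxooxazolidin-3-yl]-2-(4-methylpent-3-en-1-yl)-7-oxoheptanoate, via sodium Z-enolate 18 (not isolated)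
Conditions: NaN(SiMe3)2 (1.05 equiv), THF, −78 °C; allyl iodide (3 equiv), −78 to −45 °C
Reagents that add atoms: none
Why: Second Evans asymmetric alkylation: the imide is far more acidic than the α-branched methyl ester, so only C6 is enolised, and allyl iodide should again enter anti to the benzyl group of the (R)-auxiliary to set C6 as S, the low temperature holding back Dieckmann-type attack on the C1 ester.

Step 9
Reactants: 19 methyl (2R,6S)-6-allyl-7-[(R)-4-benzyl-2-oxooxazolidin-3-yl]-2-(4-methylpent-3-en-1-yl)-7-oxoheptanoate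
Product: 21 (2R,6S)-6-allyl-2-(4-methylpent-3-en-1-yl)heptanedioic acid 1-methyl ester, via peroxy acid 20 (not isolated)
Conditions: LiOH, H2O2, THF/H2O, 0 °C; then Na2SO3; 1 M HCl to pH 3
Reagents that add atoms: hydrogen peroxide, OO
Why: Hydroperoxide hydrolysis of the imide (LiOOH cleavage): the hydroperoxide anion should attack the exocyclic imide carbonyl much faster than hydroxide attacks the hindered methyl ester, sulfite then reduces the peroxy acid, and neither stereocentre is enolised at 0 °C.

Step 10
Reactants: 21 (2R,6S)-6-allyl-2-(4-methylpent-3-en-1-yl)heptanedioic acid 1-methyl ester; 22 2-(trimethylsilyl)ethanol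
Product: 23 1-methyl 7-[2-(trimethylsilyl)ethyl] (2R,6S)-6-allyl-2-(4-methylpent-3-en-1-yl)heptanedioate
Conditions: EDC hydrochloride, DMAP (cat.), CH2Cl2, 0 °C to rt
Reagents that add atoms: none
Why: Steglich esterification: carbodiimide activation with catalytic DMAP should esterify the α,α-dialkyl acid without epimerising C6, and this ester is chosen because fluoride alone removes it later.

Step 11
Reactants: 24 2-bromoprop-2-en-1-ol; 25 acrolein dimethyl acetal
Product: 26 2-bromo-3-[(1-methoxyprop-2-en-1-yl)oxy]prop-1-ene (racemic)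
Conditions: 25 (6 equiv), PPTS (5 mol%), 5 Å MS, toluene, 60 °C
Reagents that add atoms: none
Why: Acid-catalysed transacetalisation: PPTS generates the methoxy-allyl oxocarbenium ion, which the alcohol should capture, and excess acetal with removal of methanol drives the exchange on a cheap building block instead of on the late intermediate.

Step 12
Reactants: 23 1-methyl 7-[2-(trimethylsilyl)ethyl] (2R,6S)-6-allyl-2-(4-methylpent-3-en-1-yl)heptanedioate; 26 2-bromo-3-[(1-methoxyprop-2-en-1-yl)oxy]prop-1-ene
Product: 28 1-methyl 7-[2-(trimethylsilyl)ethyl] (2R,6S)-6-{4-[(1-methoxyprop-2-en-1-yl)oxymethyl]pent-4-en-1-yl}-2-(4-methylpent-3-en-1-yl)heptanedioate (both acetal epimers), via B-alkyl-9-BBN adduct 27 (not isolated)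
Conditions: 9-BBN (1.2 equiv), THF, 0 °C to rt; then aq. Cs2CO3, 26, PdCl2(dppf) (5 mol%), AsPh3 (10 mol%), DMF, rt
Reagents that add atoms: none
Why: B-alkyl Suzuki–Miyaura coupling: 9-BBN should hydroborate only the monosubstituted alkene of 23, and once the aqueous base has destroyed residual B–H the alkylborane should couple with the alkenyl bromide under palladium catalysis, mild carbonate leaving both esters and the acetal intact.

Step 13
Reactants: 28 1-methyl 7-[2-(trimethylsilyl)ethyl] (2R,6S)-6-{4-[(1-methoxyprop-2-en-1-yl)oxymethyl]pent-4-en-1-yl}-2-(4-methylpent-3-en-1-yl)heptanedioate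
Product: 30 1-methyl 7-[2-(trimethylsilyl)ethyl] (2R,6S)-6-[3-(furan-3-yl)propyl]-2-(4-methylpent-3-en-1-yl)heptanedioate, via 2-methoxy-2,5-dihydrofuran 29 (not isolated)
Conditions: second-generation Grubbs catalyst RuCl2(=CHPh)(PCy3)(H2IMes) (5 mol%), CH2Cl2 (0.01 M), 40 °C, argon sparge; then PPTS (20 mol%), rt
Reagents that add atoms: none
Why: The ruthenium benzylidene should first exchange with the unhindered acetal vinyl group, the new alkylidene then adds across the tethered 1,1-disubstituted alkene in a [2+2] step, and cycloreversion releases ethylene while forming the C3=C4 bond of 29. The ring is closed as a five-membered ring by olefin metathesis at carbon, its two C–O bonds being in place beforehand. PPTS then ionises the cyclic acetal to an oxocarbenium ion and loss of a proton from the ring CH2 completes the elimination of methanol to the furan. Closest known reaction type: metathesis closure of acrolein-derived mixed allyl acetals to 2-alkoxy-2,5-dihydrofurans and their acid-induced conversion into furans. No stereocentre is created and the acetal centre is erased, so both epimers of 28 should give the same product. The step needs site selectivity among three alkenes, which the substrate supplies: the catalyst loads at the monosubstituted vinyl group and the five-membered closure onto the neighbouring methylene alkene should outrun any reaction at the distant trisubstituted alkene, while high dilution and venting of ethylene guard against dimers and ethenolysis.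

Step 14
Reactants: 30 1-methyl 7-[2-(trimethylsilyl)ethyl] (2R,6S)-6-[3-(furan-3-yl)propyl]-2-(4-methylpent-3-en-1-yl)heptanedioate
Product: 31 (2R,6S)-6-[3-(furan-3-yl)propyl]-2-(4-methylpent-3-en-1-yl)heptanedioic acid 1-methyl ester (target)
Conditions: Bu4NF, THF, 0 °C to rt; then cold 0.1 M HCl to pH 4
Reagents that add atoms: none
Why: Fluoride-induced fragmentation of the 2-(trimethylsilyl)ethyl ester: attack at silicon should expel ethylene and the carboxylate, leaving the methyl ester, furan, alkene and both stereocentres unchanged.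

Compound list
1 | (4-carboxybutyl)triphenylphosphonium bromide | OC(=O)CCCC[P+](c1ccccc1)(c1ccccc1)c1ccccc1.[Br-] | starting material
2 | acetone | CC(C)=O | starting material
3 | sodium 5-(triphenylphosphoranylidene)pentanoate | [Na+].[O-]C(=O)CCCC=P(c1ccccc1)(c1ccccc1)c1ccccc1 | intermediate
4 | 6-methylhept-5-enoic acid | CC(C)=CCCCC(=O)O | intermediate
5 | (R)-4-benzyloxazolidin-2-one | O=C1N[C@H](Cc2ccccc2)CO1 | starting material
6 | 6-methylhept-5-enoic pivalic anhydride | CC(C)=CCCCC(=O)OC(=O)C(C)(C)C | intermediate
7 | (R)-4-benzyl-3-(6-methylhept-5-enoyl)oxazolidin-2-one | CC(C)=CCCCC(=O)N1[C@H](Cc2ccccc2)COC1=O | intermediate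
8 | allyl iodide (3-iodoprop-1-ene) | C=CCI | starting material
9 | sodium (Z)-enolate of 7 | CC(C)=CCC/C=C(\[O-])N1[C@H](Cc2ccccc2)COC1=O.[Na+] | intermediate
10 | (R)-4-benzyl-3-[(S)-2-allyl-6-methylhept-5-enoyl]oxazolidin-2-one | O=C([C@@H](CCC=C(C)C)CC=C)N1[C@H](Cc2ccccc2)COC1=O | intermediate
11 | methyl (S)-2-allyl-6-methylhept-5-enoate | COC(=O)[C@@H](CCC=C(C)C)CC=C | intermediate
12 | allyl bromoacetate | C=CCOC(=O)CBr | starting material
13 | methyl (R)-2-[3-(9-borabicyclo[3.3.1]nonan-9-yl)propyl]-6-methylhept-5-enoate | COC(=O)[C@@H](CCC=C(C)C)CCCB1C2CCCC1CCC2 | intermediate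
14 | 7-allyl 1-methyl (R)-2-(4-methylpent-3-en-1-yl)heptanedioate | COC(=O)[C@@H](CCC=C(C)C)CCCCC(=O)OCC=C | intermediate
15 | (R)-2-(4-methylpent-3-en-1-yl)heptanedioic acid 1-methyl ester | COC(=O)[C@@H](CCC=C(C)C)CCCCC(=O)O | intermediate
16 | mixed pivalic anhydride of 15 at C7 | COC(=O)[C@@H](CCC=C(C)C)CCCCC(=O)OC(=O)C(C)(C)C | intermediate
17 | methyl (R)-7-[(R)-4-benzyl-2-oxooxazolidin-3-yl]-2-(4-methylpent-3-en-1-yl)-7-oxoheptanoate | COC(=O)[C@@H](CCC=C(C)C)CCCCC(=O)N1[C@H](Cc2ccccc2)COC1=O | intermediate
18 | sodium (Z)-enolate of 17 (C6=C7) | COC(=O)[C@@H](CCC=C(C)C)CCC/C=C(\[O-])N1[C@H](Cc2ccccc2)COC1=O.[Na+] | intermediate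
19 | methyl (2R,6S)-6-allyl-7-[(R)-4-benzyl-2-oxooxazolidin-3-yl]-2-(4-methylpent-3-en-1-yl)-7-oxoheptanoate | COC(=O)[C@@H](CCC=C(C)C)CCC[C@@H](CC=C)C(=O)N1[C@H](Cc2ccccc2)COC1=O | intermediate
20 | peroxy acid of 21 (C7 as C(=O)OOH) | COC(=O)[C@@H](CCC=C(C)C)CCC[C@@H](CC=C)C(=O)OO | intermediate
21 | (2R,6S)-6-allyl-2-(4-methylpent-3-en-1-yl)heptanedioic acid 1-methyl ester | COC(=O)[C@@H](CCC=C(C)C)CCC[C@@H](CC=C)C(=O)O | intermediate
22 | 2-(trimethylsilyl)ethanol | C[Si](C)(C)CCO | starting material
23 | 1-methyl 7-[2-(trimethylsilyl)ethyl] (2R,6S)-6-allyl-2-(4-methylpent-3-en-1-yl)heptanedioate | COC(=O)[C@@H](CCC=C(C)C)CCC[C@@H](CC=C)C(=O)OCC[Si](C)(C)C | intermediate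
24 | 2-bromoprop-2-en-1-ol | OCC(Br)=C | starting material
25 | acrolein dimethyl acetal | COC(OC)C=C | starting material
26 | 2-bromo-3-[(1-methoxyprop-2-en-1-yl)oxy]prop-1-ene (racemic) | C=CC(OC)OCC(Br)=C | intermediate
27 | 1-methyl 7-[2-(trimethylsilyl)ethyl] (2R,6R)-6-[3-(9-borabicyclo[3.3.1]nonan-9-yl)propyl]-2-(4-methylpent-3-en-1-yl)heptanedioate (6R by priority change only) | COC(=O)[C@@H](CCC=C(C)C)CCC[C@@H](CCCB1C2CCCC1CCC2)C(=O)OCC[Si](C)(C)C | intermediate
28 | 1-methyl 7-[2-(trimethylsilyl)ethyl] (2R,6S)-6-{4-[(1-methoxyprop-2-en-1-yl)oxymethyl]pent-4-en-1-yl}-2-(4-methylpent-3-en-1-yl)heptanedioate, both acetal epimers | COC(=O)[C@@H](CCC=C(C)C)CCC[C@@H](CCCC(=C)COC(OC)C=C)C(=O)OCC[Si](C)(C)C | intermediate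
29 | 1-methyl 7-[2-(trimethylsilyl)ethyl] (2R,6S)-6-[3-(5-methoxy-2,5-dihydrofuran-3-yl)propyl]-2-(4-methylpent-3-en-1-yl)heptanedioate, both acetal epimers | COC(=O)[C@@H](CCC=C(C)C)CCC[C@@H](CCCC1=CC(OC)OC1)C(=O)OCC[Si](C)(C)C | intermediate
30 | 1-methyl 7-[2-(trimethylsilyl)ethyl] (2R,6S)-6-[3-(furan-3-yl)propyl]-2-(4-methylpent-3-en-1-yl)heptanedioate | COC(=O)[C@@H](CCC=C(C)C)CCC[C@@H](CCCc1ccoc1)C(=O)OCC[Si](C)(C)C | intermediate
31 | (2R,6S)-6-[3-(furan-3-yl)propyl]-2-(4-methylpent-3-en-1-yl)heptanedioic acid 1-methyl ester | COC(=O)[C@@H](CCC=C(C)C)CCC[C@@H](CCCc1ccoc1)C(=O)O | target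

Total step count: 14. Longest linear sequence: 13 (steps 1–10, 12, 13 and 14); step 11 is a one-step branch.

Steps most likely to fail

Step 13. The catalyst may turn over slowly at the 1,1-disubstituted alkene, so that the open acetal ionises or oligomerises through its vinyl group, or ethylene cuts the trisubstituted alkene, before the ring closes. The fallback sets out from 23 and comes back at 30. The alkylborane 27 is generated from 23 as in step 12 and coupled instead with commercial 3-bromofuran under PdCl2(dppf)/AsPh3/Cs2CO3 in DMF/H2O. This B-alkyl Suzuki–Miyaura coupling brings in the finished heteroaromatic ring, forms no ring at all and needs no new compound.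

Step 5. The borate may fail to rearrange cleanly: protonolysis of the bromoacetate enolate, migration of a ring B–C bond of the bicycle, or base-induced ester exchange would erode the two-carbon extension. The fallback sets out from 11 and comes back at 15. The same borane 13 is coupled with (Z)-1-bromo-2-ethoxyethene (PdCl2(dppf), K3PO4, DMF/H2O, rt) to give the enol ether methyl (R)-2-[(Z)-5-ethoxypent-4-en-1-yl]-6-methylhept-5-enoate F1. Brief treatment with dilute HCl in THF at 0 °C unmasks the aldehyde methyl (R)-6-methyl-2-(5-oxopentyl)hept-5-enoate F2. Pinnick oxidation (NaClO2, NaH2PO4, 2-methylbut-2-ene, t-BuOH/H2O) then gives acid 15, which re-enters at step 7.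

Step 12. The alkenyl-palladium intermediate may lose its β-alkoxy group, or the acetal may not survive the aqueous basic coupling, so that protodeboronation takes over. The fallback sets out from 23 and comes back at 28. Borane 27 is coupled with unprotected 2-bromoprop-2-en-1-ol 24 to give the allylic alcohol 1-methyl 7-[2-(trimethylsilyl)ethyl] (2R,6S)-6-[4-(hydroxymethyl)pent-4-en-1-yl]-2-(4-methylpent-3-en-1-yl)heptanedioate F3. The acetal is then put on last by PPTS-catalysed exchange with excess 25 as in step 11, giving 28.

Further compounds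
F0 | step 13 | none | none
F1 | step 5 | methyl (R)-2-[(Z)-5-ethoxypent-4-en-1-yl]-6-methylhept-5-enoate | COC(=O)[C@@H](CCC=C(C)C)CCC/C=C\OCC
F2 | step 5 | methyl (R)-6-methyl-2-(5-oxopentyl)hept-5-enoate | COC(=O)[C@@H](CCC=C(C)C)CCCCC=O
F3 | step 12 | 1-methyl 7-[2-(trimethylsilyl)ethyl] (2R,6S)-6-[4-(hydroxymethyl)pent-4-en-1-yl]-2-(4-methylpent-3-en-1-yl)heptanedioate | COC(=O)[C@@H](CCC=C(C)C)CCC[C@@H](CCCC(=C)CO)C(=O)OCC[Si](C)(C)C
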